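**Plan**
The 14-membered lactone holds a syn aldol unit at C9 (ketone)–C10 (methyl)–C11 (hydroxyl), flanked by the epimerisable C8 and by the O13 acyloxy group β to C11. C10 with its methyl is a vinyl ketone CH=CH2 that has taken up one hydride, so this unit can be made last and without amine or alkoxide base.
Cuts, in retrosynthetic order: the C3/C5 acetonide; C10–C11 (ring opening to an enone aldehyde); the O13–C1 ester; C4–C5 (aldol); C9–C10 (vinyl addition) and C12–C13 (aldol).
Forward: the C5–C10 aldehyde (from meso-2,4-dimethylglutaric anhydride) and a C1–C4 β-ketoimide give the C1–C10 acid; this is esterified with the C11–C13 alcohol; enone and aldehyde are unveiled; the single ring closes at C10–C11; the acetonide is removed.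
Stereochemistry: C6/C8 from lipase desymmetrisation of a meso diol; C2 from an Evans aldol; C4/C5 from the C2-controlled titanium aldol; C3 from chelate-controlled reduction; C12/C13 from an Evans syn aldol with acetaldehyde; C10/C11 from the Z-enolate chair of the ring closure under control of C12.

Key step: step 21

Remark: positions are given in macrolide numbering (C1 lactone carbonyl to C13); the C9 carbinol carbon of compounds 7–10, 17–20 and 27–29 is carried as a mixture of both epimers because step 20 oxidises it to the ketone, so names give it as RS and SMILES leave it undefined (TBSO = tert-butyldimethylsilyloxy).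

**Step 1**
Reactants: 1 2,4-dimethylglutaric acid (commercial mixture of meso and racemic isomers)
Product: 2 meso-2,4-dimethylglutaric anhydride, cis-(3R,5S)-3,5-dimethyloxane-2,6-dione
Conditions: Ac2O, reflux; evaporate; recrystallise (EtOAc/hexane)
Reagents that add atoms: none
Why: Cyclodehydration by acyl exchange with acetic anhydride gives the six-membered anhydride, and at reflux the two α-centres epimerise through the enol so that the mixture should converge on the more stable, crystalline cis (meso) isomer.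

**Step 2**
Reactants: 2 meso-2,4-dimethylglutaric anhydride
Product: 3 meso-(2R,4S)-2,4-dimethylpentane-1,5-diol
Conditions: LiAlH4, THF, 0 °C to reflux
Reagents that add atoms: none
Why: Hydride reduction of a cyclic anhydride to the diol is fast relative to enolisation, so the cis relationship of the two methyl groups should be kept.

**Step 3**
Reactants: 3 meso-(2R,4S)-2,4-dimethylpentane-1,5-diol
Product: 4 (2S,4R)-5-hydroxy-2,4-dimethylpentyl acetate
Conditions: Amano lipase AK (Pseudomonas fluorescens), vinyl acetate, THF, rt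
Reagents that add atoms: vinyl acetate, CC(=O)OC=C
Why: Lipase-catalysed desymmetrisation by irreversible transesterification acylates the hydroxymethyl group on the (S)-configured carbon of the meso diol, which fixes C6 as S and C8 as R and leaves the C9 hydroxyl free.

**Step 4**
Reactants: 4 (2S,4R)-5-hydroxy-2,4-dimethylpentyl acetate
Product: 5 (2S,4R)-2,4-dimethyl-5-oxopentyl acetate
Conditions: TEMPO (cat.), PhI(OAc)2, CH2Cl2, rt
Reagents that add atoms: none
Why: The oxoammonium (TEMPO) oxidation of a primary alcohol stops at the aldehyde under non-basic conditions, so the α-methyl centre C8 and the acetate are expected to survive.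

**Step 5**
Reactants: 5 (2S,4R)-2,4-dimethyl-5-oxopentyl acetate; 6 vinylmagnesium bromide
Product: 7 (2S,4R,5RS)-5-hydroxy-2,4-dimethylhept-6-en-1-yl acetate
Conditions: CH2=CHMgBr (1.1 equiv), THF, −78 °C; aq. NH4Cl
Reagents that add atoms: none
Why: Grignard addition takes place at the aldehyde, which at −78 °C is far more electrophilic than the acetate, and the new C9 carbinol may form as a mixture of epimers because it ends as the ketone.

**Step 6**
Reactants: 7 (2S,4R,5RS)-5-hydroxy-2,4-dimethylhept-6-en-1-yl acetate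
Product: 8 (2S,4R,5RS)-5-TBSO-2,4-dimethylhept-6-en-1-yl acetate
Conditions: TBSCl, imidazole, DMF, rt
Reagents that add atoms: tert-butyldimethylsilyl chloride, CC(C)(C)[Si](C)(C)Cl
Why: Imidazole-promoted silylation gives a secondary silyl ether that should withstand methanolysis, TiCl4 at low temperature, borohydride, hydroperoxide and acylation conditions downstream.

**Step 7**
Reactants: 8 (2S,4R,5RS)-5-TBSO-2,4-dimethylhept-6-en-1-yl acetate
Product: 9 (2S,4R,5RS)-5-TBSO-2,4-dimethylhept-6-en-1-ol
Conditions: K2CO3 (cat.), MeOH, 0 °C to rt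
Reagents that add atoms: none
Why: Base-catalysed transesterification with methanol removes the acetate without touching the secondary silyl ether.

**Step 8**
Reactants: 9 (2S,4R,5RS)-5-TBSO-2,4-dimethylhept-6-en-1-ol
Product: 10 (2S,4R,5RS)-5-TBSO-2,4-dimethylhept-6-enal (C5–C10 aldehyde)
Conditions: TEMPO (cat.), PhI(OAc)2, CH2Cl2, rt; used at once
Reagents that add atoms: none
Why: The same non-basic TEMPO oxidation as in step 4 gives the aldehyde, which is used directly so that the C6 centre is not exposed to epimerisation.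

**Step 9**
Reactants: 11 (R)-4-benzyl-3-propionyloxazolidin-2-one; 12 propanal
Product: 14 (R)-4-benzyl-3-[(2R,3S)-3-hydroxy-2-methylpentanoyl]oxazolidin-2-one, via dibutylboron Z-enolate 13 (not isolated)
Conditions: Bu2BOTf, Et3N, CH2Cl2, −78 to 0 °C; EtCHO, −78 to 0 °C; H2O2, pH 7 buffer, MeOH
Reagents that add atoms: none
Why: In this Evans syn aldol reaction the Z-boron enolate reacts through a Zimmerman–Traxler chair and the benzyl group of the (R)-auxiliary directs the aldehyde to one face, giving the (2R,3S) adduct, of which only C2 is needed later.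

**Step 10**
Reactants: 14 (R)-4-benzyl-3-[(2R,3S)-3-hydroxy-2-methylpentanoyl]oxazolidin-2-one
Product: 15 (R)-4-benzyl-3-[(R)-2-methyl-3-oxopentanoyl]oxazolidin-2-one
Conditions: SO3·pyridine, DMSO, Et3N, CH2Cl2, −10 to 0 °C
Reagents that add atoms: none
Why: Parikh–Doering oxidation gives the β-ketoimide without epimerising C2, whose C–H bond is held in the plane of the imide carbonyl by allylic 1,3-strain and is therefore kinetically non-acidic.

**Step 11**
Reactants: 15 (R)-4-benzyl-3-[(R)-2-methyl-3-oxopentanoyl]oxazolidin-2-one; 10 (2S,4R,5RS)-5-TBSO-2,4-dimethylhept-6-enal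
Product: 17 (R)-4-benzyl-3-[(2R,4R,5S,6S,8R,9RS)-9-TBSO-5-hydroxy-2,4,6,8-tetramethyl-3-oxoundec-10-enoyl]oxazolidin-2-one, via trichlorotitanium Z-enolate 16 (not isolated)
Conditions: TiCl4, iPr2NEt, CH2Cl2, −10 °C; then 10, −78 °C
Reagents that add atoms: none
Why: In this titanium-mediated aldol reaction of a β-ketoimide, enolisation occurs only toward C4 to a chelated Z-enolate that adds through a closed chair on the face set by the C2 methyl group, which should give the 2,4-syn-4,5-syn (4R,5S) adduct, and the 5,6-anti (anti-Felkin) sense required is the one a Z-enolate prefers with an α-methyl aldehyde.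

**Step 12**
Reactants: 17 the 3-oxo-5-hydroxy imide
Product: 18 (R)-4-benzyl-3-[(2R,3S,4R,5S,6S,8R,9RS)-9-TBSO-3,5-dihydroxy-2,4,6,8-tetramethylundec-10-enoyl]oxazolidin-2-one
Conditions: Zn(BH4)2, CH2Cl2/Et2O, −78 to −20 °C
Reagents that add atoms: none
Why: Chelation-controlled reduction of the β-hydroxy ketone delivers hydride to the zinc chelate of O5 and the C3 carbonyl from its less hindered face, which should set C3 as S in a 3,5-syn diol.

**Step 13**
Reactants: 18 the 3,5-syn diol imide
Product: 19 (R)-4-benzyl-3-[(2R,3S,4R,5S,6S,8R,9RS)-9-TBSO-3,5-(isopropylidenedioxy)-2,4,6,8-tetramethylundec-10-enoyl]oxazolidin-2-one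
Conditions: Me2C(OMe)2, camphorsulfonic acid (cat.), CH2Cl2, rt
Reagents that add atoms: 2,2-dimethoxypropane, COC(C)(C)OC
Why: Acid-catalysed transacetalisation forms the chair acetonide of the syn-1,3-diol, which masks both hydroxyls in one step and stiffens the C1–C6 segment for the later ring closure.

**Step 14**
Reactants: 19 the acetonide imide
Product: 20 (2R,3S,4R,5S,6S,8R,9RS)-9-TBSO-3,5-(isopropylidenedioxy)-2,4,6,8-tetramethylundec-10-enoic acid (C1–C10 acid)
Conditions: LiOH, H2O2, THF/H2O, 0 °C; Na2SO3; aq. HCl to pH 4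
Reagents that add atoms: hydrogen peroxide (as LiOOH), OO
Why: In this hydroperoxide cleavage of an N-acyloxazolidinone the α-effect nucleophile attacks the exocyclic carbonyl selectively and is too weakly basic to epimerise C2, while the silyl ether, the acetonide and the terminal alkene are inert.

**Step 15**
Reactants: 21 (S)-4-benzyl-3-propionyloxazolidin-2-one; 22 acetaldehyde
Product: 24 (S)-4-benzyl-3-[(2S,3R)-3-hydroxy-2-methylbutanoyl]oxazolidin-2-one, via dibutylboron Z-enolate 23 (not isolated)
Conditions: Bu2BOTf, Et3N, CH2Cl2, −78 to 0 °C; MeCHO, −78 to 0 °C; H2O2, pH 7 buffer, MeOH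
Reagents that add atoms: none
Why: This Evans syn aldol reaction with the (S)-auxiliary sets C12 and C13 as the (2S,3R) syn pair through the Z-boron enolate chair.

**Step 16**
Reactants: 24 (S)-4-benzyl-3-[(2S,3R)-3-hydroxy-2-methylbutanoyl]oxazolidin-2-one
Product: 25 (2R,3R)-2-methylbutane-1,3-diol
Conditions: LiBH4, MeOH (1 equiv), THF, 0 °C
Reagents that add atoms: none
Why: Reductive cleavage of the N-acyloxazolidinone releases the primary alcohol and the auxiliary without touching the two stereocentres.

**Step 17**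
Reactants: 25 (2R,3R)-2-methylbutane-1,3-diol
Product: 26 (2R,3R)-4-TBSO-3-methylbutan-2-ol (C11–C13 alcohol)
Conditions: TBSCl (1.0 equiv), imidazole, CH2Cl2, −20 to 0 °C
Reagents that add atoms: tert-butyldimethylsilyl chloride, CC(C)(C)[Si](C)(C)Cl
Why: Silylation with a bulky silyl chloride is selective for the primary hydroxyl and leaves the C13 secondary hydroxyl free for the ester bond.

**Step 18**
Reactants: 20 the C1–C10 acid; 26 (2R,3R)-4-TBSO-3-methylbutan-2-ol
Product: 28 (2R,3R)-4-TBSO-3-methylbutan-2-yl (2R,3S,4R,5S,6S,8R,9RS)-9-TBSO-3,5-(isopropylidenedioxy)-2,4,6,8-tetramethylundec-10-enoate, via mixed trichlorobenzoic anhydride 27 (not isolated)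
Conditions: 2,4,6-Cl3C6H2COCl, Et3N, toluene, rt; then 26, DMAP, toluene, rt
Reagents that add atoms: none
Why: In this Yamaguchi esterification DMAP attacks the mixed anhydride only at the aliphatic carbonyl and the acylpyridinium formed acylates the secondary alcohol, a reaction type that tolerates α-branched β-alkoxy acids.

**Step 19**
Reactants: 28 the bis-silyl ester
Product: 29 (2R,3R)-4-hydroxy-3-methylbutan-2-yl (2R,3S,4R,5S,6S,8R,9RS)-9-hydroxy-3,5-(isopropylidenedioxy)-2,4,6,8-tetramethylundec-10-enoate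
Conditions: HF·pyridine, pyridine, THF, 0 °C to rt
Reagents that add atoms: none
Why: Fluoride-mediated desilylation in a pyridine-buffered medium should remove both silyl ethers while the acetonide and the ester stay intact and acyl migration from O13 to O11 is not promoted.

**Step 20**
Reactants: 29 the C9,C11 diol ester
Product: 30 (2R,3S)-3-methyl-4-oxobutan-2-yl (2R,3S,4R,5S,6S,8R)-3,5-(isopropylidenedioxy)-2,4,6,8-tetramethyl-9-oxoundec-10-enoate (seco enone aldehyde)
Conditions: Dess–Martin periodinane (3 equiv), pyridine, CH2Cl2, 0 °C to rt; filtration through silica; used at once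
Reagents that add atoms: none
Why: Dess–Martin oxidation converts the allylic carbinol into the vinyl ketone and the primary alcohol into the aldehyde in one operation under near-neutral conditions, which should spare the C8 and C12 centres and the β-acyloxy aldehyde.

**Step 21**
Reactants: 30 the seco enone aldehyde
Product: 31 (3R,4S,5R,6S,7S,9R,11R,12S,13R,14R)-12-hydroxy-4,6-(isopropylidenedioxy)-3,5,7,9,11,13,14-heptamethyl-1-oxacyclotetradecane-2,10-dione (3,5-O-isopropylidene-8,8a-deoxyoleandolide)
Conditions: Rh(cod)2OTf (20 mol %), (2-furyl)3P (48 mol %), Li2CO3 (40 mol %), H2 (1 atm), CH2Cl2, 25 °C; 30 added by syringe pump over 12 h, final 2 mM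
Reagents that add atoms: none
Why: Proposed new method: heterolytic activation of H2 by the cationic monovalent rhodium–tri(2-furyl)phosphine complex (Li2CO3 takes up the proton) gives a rhodium monohydride that hydrometallates the s-cis vinyl ketone, creating the C10 methyl and a Z-configured oxygen-bound rhodium enolate located only at C10; this enolate adds to the C11 aldehyde and H2 cleaves the rhodium aldolate, the closest known reactions being the intermolecular hydrogen-mediated rhodium reductive aldol coupling of vinyl ketones with aldehydes and reductive aldol cyclisations to five- and six-membered rings. The 14-membered ring closes in a 14-(enolendo)-exo-trig mode, C10 attacking the C11 carbonyl whose oxygen stays outside the ring. C10 and C11 are set together by the Z-enolate in a closed Zimmerman–Traxler chair, which gives the 10,11-syn relationship, and the C12 centre selects the aldehyde face on which the C10 methyl and the C12 branch avoid a syn-pentane contact, which gives 11,12-anti. The step needs enolate formation at C10 only, no epimerisation at C8 or C12 and no elimination of the C13 carboxylate, and the hydride route to the enolate in the absence of amine or alkoxide secures these. It also needs aldol capture to outrun hydrogenolysis of the enolate and coupling between two molecules, which slow addition of 30 to the catalyst under one atmosphere of H2 and the turn imposed by the C3/C5 acetonide are meant to favour.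

**Step 22**
Reactants: 31 3,5-O-isopropylidene-8,8a-deoxyoleandolide
Product: 32 8,8a-deoxyoleandolide, (3R,4S,5R,6S,7S,9R,11R,12S,13R,14R)-4,6,12-trihydroxy-3,5,7,9,11,13,14-heptamethyl-1-oxacyclotetradecane-2,10-dione
Conditions: 1 M aq. HCl, THF, rt
Reagents that add atoms: none
Why: Acid-catalysed acetal hydrolysis frees the C3 and C5 hydroxyls, and the β-hydroxy ketone and the lactone of this macrolide class are expected to tolerate dilute aqueous acid at room temperature.

**Compound list**
1 | 2,4-dimethylglutaric acid (mixture of meso and racemic isomers) | CC(CC(C)C(=O)O)C(=O)O | starting material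
2 | meso-2,4-dimethylglutaric anhydride, cis-(3R,5S)-3,5-dimethyloxane-2,6-dione | O=C1[C@@H](C)C[C@@H](C)C(=O)O1 | intermediate
3 | meso-(2R,4S)-2,4-dimethylpentane-1,5-diol | OC[C@@H](C)C[C@@H](C)CO | intermediate
4 | (2S,4R)-5-hydroxy-2,4-dimethylpentyl acetate | CC(=O)OC[C@@H](C)C[C@@H](C)CO | intermediate
5 | (2S,4R)-2,4-dimethyl-5-oxopentyl acetate | CC(=O)OC[C@@H](C)C[C@@H](C)C=O | intermediate
6 | vinylmagnesium bromide | C=C[Mg]Br | starting material
7 | (2S,4R,5RS)-5-hydroxy-2,4-dimethylhept-6-en-1-yl acetate | CC(=O)OC[C@@H](C)C[C@@H](C)C(O)C=C | intermediate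
8 | (2S,4R,5RS)-5-[(tert-butyldimethylsilyl)oxy]-2,4-dimethylhept-6-en-1-yl acetate | CC(=O)OC[C@@H](C)C[C@@H](C)C(O[Si](C)(C)C(C)(C)C)C=C | intermediate
9 | (2S,4R,5RS)-5-[(tert-butyldimethylsilyl)oxy]-2,4-dimethylhept-6-en-1-ol | OC[C@@H](C)C[C@@H](C)C(O[Si](C)(C)C(C)(C)C)C=C | intermediate
10 | (2S,4R,5RS)-5-[(tert-butyldimethylsilyl)oxy]-2,4-dimethylhept-6-enal | O=C[C@@H](C)C[C@@H](C)C(O[Si](C)(C)C(C)(C)C)C=C | intermediate
11 | (R)-4-benzyl-3-propionyloxazolidin-2-one | CCC(=O)N1[C@H](Cc2ccccc2)COC1=O | starting material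
12 | propanal | CCC=O | starting material
13 | (Z)-dibutylboron enolate of 11 (formed in the flask, not isolated) | C/C=C(\OB(CCCC)CCCC)N1[C@H](Cc2ccccc2)COC1=O | intermediate
14 | (R)-4-benzyl-3-[(2R,3S)-3-hydroxy-2-methylpentanoyl]oxazolidin-2-one | CC[C@H](O)[C@@H](C)C(=O)N1[C@H](Cc2ccccc2)COC1=O | intermediate
15 | (R)-4-benzyl-3-[(R)-2-methyl-3-oxopentanoyl]oxazolidin-2-one | CCC(=O)[C@@H](C)C(=O)N1[C@H](Cc2ccccc2)COC1=O | intermediate
16 | trichlorotitanium (Z)-enolate of 15 at C3–C4 (formed in the flask, not isolated) | C/C=C(\O[Ti](Cl)(Cl)Cl)[C@@H](C)C(=O)N1[C@H](Cc2ccccc2)COC1=O | intermediate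
17 | (R)-4-benzyl-3-[(2R,4R,5S,6S,8R,9RS)-9-[(tert-butyldimethylsilyl)oxy]-5-hydroxy-2,4,6,8-tetramethyl-3-oxoundec-10-enoyl]oxazolidin-2-one | O=C(N1[C@H](Cc2ccccc2)COC1=O)[C@H](C)C(=O)[C@H](C)[C@@H](O)[C@@H](C)C[C@@H](C)C(O[Si](C)(C)C(C)(C)C)C=C | intermediate
18 | (R)-4-benzyl-3-[(2R,3S,4R,5S,6S,8R,9RS)-9-[(tert-butyldimethylsilyl)oxy]-3,5-dihydroxy-2,4,6,8-tetramethylundec-10-enoyl]oxazolidin-2-one | O=C(N1[C@H](Cc2ccccc2)COC1=O)[C@H](C)[C@@H](O)[C@H](C)[C@@H](O)[C@@H](C)C[C@@H](C)C(O[Si](C)(C)C(C)(C)C)C=C | intermediate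
19 | (R)-4-benzyl-3-[(2R,3S,4R,5S,6S,8R,9RS)-9-[(tert-butyldimethylsilyl)oxy]-3,5-(isopropylidenedioxy)-2,4,6,8-tetramethylundec-10-enoyl]oxazolidin-2-one | O=C(N1[C@H](Cc2ccccc2)COC1=O)[C@H](C)[C@H]3OC(C)(C)O[C@H]([C@H]3C)[C@@H](C)C[C@@H](C)C(O[Si](C)(C)C(C)(C)C)C=C | intermediate
20 | (2R,3S,4R,5S,6S,8R,9RS)-9-[(tert-butyldimethylsilyl)oxy]-3,5-(isopropylidenedioxy)-2,4,6,8-tetramethylundec-10-enoic acid | OC(=O)[C@H](C)[C@H]1OC(C)(C)O[C@H]([C@H]1C)[C@@H](C)C[C@@H](C)C(O[Si](C)(C)C(C)(C)C)C=C | intermediate
21 | (S)-4-benzyl-3-propionyloxazolidin-2-one | CCC(=O)N1[C@@H](Cc2ccccc2)COC1=O | starting material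
22 | acetaldehyde | CC=O | starting material
23 | (Z)-dibutylboron enolate of 21 (formed in the flask, not isolated) | C/C=C(\OB(CCCC)CCCC)N1[C@@H](Cc2ccccc2)COC1=O | intermediate
24 | (S)-4-benzyl-3-[(2S,3R)-3-hydroxy-2-methylbutanoyl]oxazolidin-2-one | C[C@@H](O)[C@H](C)C(=O)N1[C@@H](Cc2ccccc2)COC1=O | intermediate
25 | (2R,3R)-2-methylbutane-1,3-diol | C[C@@H](O)[C@H](C)CO | intermediate
26 | (2R,3R)-4-[(tert-butyldimethylsilyl)oxy]-3-methylbutan-2-ol | C[C@@H](O)[C@H](C)CO[Si](C)(C)C(C)(C)C | intermediate
27 | mixed anhydride of acid 20 with 2,4,6-trichlorobenzoic acid (formed in the flask, not isolated) | O=C(OC(=O)c1c(Cl)cc(Cl)cc1Cl)[C@H](C)[C@H]2OC(C)(C)O[C@H]([C@H]2C)[C@@H](C)C[C@@H](C)C(O[Si](C)(C)C(C)(C)C)C=C | intermediate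
28 | (2R,3R)-4-[(tert-butyldimethylsilyl)oxy]-3-methylbutan-2-yl (2R,3S,4R,5S,6S,8R,9RS)-9-[(tert-butyldimethylsilyl)oxy]-3,5-(isopropylidenedioxy)-2,4,6,8-tetramethylundec-10-enoate | CC(C)(C)[Si](C)(C)OC[C@@H](C)[C@@H](C)OC(=O)[C@H](C)[C@H]1OC(C)(C)O[C@H]([C@H]1C)[C@@H](C)C[C@@H](C)C(O[Si](C)(C)C(C)(C)C)C=C | intermediate
29 | (2R,3R)-4-hydroxy-3-methylbutan-2-yl (2R,3S,4R,5S,6S,8R,9RS)-9-hydroxy-3,5-(isopropylidenedioxy)-2,4,6,8-tetramethylundec-10-enoate | OC[C@@H](C)[C@@H](C)OC(=O)[C@H](C)[C@H]1OC(C)(C)O[C@H]([C@H]1C)[C@@H](C)C[C@@H](C)C(O)C=C | intermediate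
30 | (2R,3S)-3-methyl-4-oxobutan-2-yl (2R,3S,4R,5S,6S,8R)-3,5-(isopropylidenedioxy)-2,4,6,8-tetramethyl-9-oxoundec-10-enoate | O=C[C@@H](C)[C@@H](C)OC(=O)[C@H](C)[C@H]1OC(C)(C)O[C@H]([C@H]1C)[C@@H](C)C[C@@H](C)C(=O)C=C | intermediate
31 | (3R,4S,5R,6S,7S,9R,11R,12S,13R,14R)-12-hydroxy-4,6-(isopropylidenedioxy)-3,5,7,9,11,13,14-heptamethyl-1-oxacyclotetradecane-2,10-dione | O=C1[C@H](C)[C@H]2OC(C)(C)O[C@H]([C@H]2C)[C@@H](C)C[C@@H](C)C(=O)[C@H](C)[C@@H](O)[C@@H](C)[C@@H](C)O1 | intermediate
32 | 8,8a-deoxyoleandolide, (3R,4S,5R,6S,7S,9R,11R,12S,13R,14R)-4,6,12-trihydroxy-3,5,7,9,11,13,14-heptamethyl-1-oxacyclotetradecane-2,10-dione | C[C@@H]1[C@@H](O)[C@@H](C)C[C@@H](C)C(=O)[C@H](C)[C@@H](O)[C@@H](C)[C@@H](C)OC(=O)[C@H](C)[C@H]1O | target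

**Step count and risks**
Total step count: 22. Longest linear sequence: 17 steps (steps 1–8, 11–14, 18–22).

Steps most likely to fail:

1. Step 21 (ring closure). The rhodium enolate may be cleaved by H2 before it reaches the aldehyde, which would give the saturated ethyl ketone; two molecules may couple; or the aldehyde may be attacked on the wrong face. The fallback closes the same C10–C11 bond by a samarium Reformatsky-type aldol, a known route to medium and large rings. It sets out from diol 29. MnO2 (CH2Cl2, rt) should oxidise only the allylic C9 carbinol to the hydroxy enone F1. Et3SiH with (Ph3P)3RhCl (THF, 50 °C) should then add in the 1,4 sense to the vinyl ketone and silylate the primary alcohol, giving the Z-triethylsilyl enol ether with a C11 triethylsilyl ether F2. N-Bromosuccinimide (THF, −78 °C) should convert the enol ether into the α-bromo ketone F3 (C10 epimers). HF·pyridine should free the primary hydroxyl to give the bromo keto alcohol F4, and Dess–Martin periodinane should give the bromo keto aldehyde F5. SmI2 (2.2 equiv, THF, −78 °C, high dilution) should reduce the C–Br bond to a trivalent samarium enolate fixed at C10, which is expected to add to the C11 aldehyde through a chelated chair. The route is rejoined at 31.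

2. Step 20 (double oxidation). While two oxidations run in one pot, the C13 carboxylate may undergo β-elimination from the new aldehyde, or the vinyl ketone may polymerise or suffer conjugate addition during work-up. The fallback unveils the two carbonyls one at a time with oxidants that are each selective for one class of alcohol. It sets out from diol 29. TEMPO (cat.)/PhI(OAc)2 should oxidise only the primary C11 alcohol to the hydroxy aldehyde F6. Activated MnO2 (CH2Cl2) should then oxidise the allylic C9 carbinol under neutral heterogeneous conditions, and filtration delivers a solution of 30, where the route is rejoined.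

3. Step 18 (fragment union). Acyl transfer to the hindered secondary alcohol may be slow, and the activated acid may epimerise at C2 through the acylpyridinium or a ketene. The fallback transfers the acyl group from a thioester activated by a thiophilic metal, with no acylpyridinium. It sets out from imide 19. LiSEt (THF, 0 °C) should displace the auxiliary to give the S-ethyl thioester F7. AgO2CCF3 with Na2HPO4 and alcohol 26 (toluene, rt) should then give ester 28, where the route is rejoined.

**Further compounds**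
F1 | step 21 | (2R,3R)-4-hydroxy-3-methylbutan-2-yl (2R,3S,4R,5S,6S,8R)-3,5-(isopropylidenedioxy)-2,4,6,8-tetramethyl-9-oxoundec-10-enoate | OC[C@@H](C)[C@@H](C)OC(=O)[C@H](C)[C@H]1OC(C)(C)O[C@H]([C@H]1C)[C@@H](C)C[C@@H](C)C(=O)C=C
F2 | step 21 | (2R,3R)-3-methyl-4-[(triethylsilyl)oxy]butan-2-yl (2R,3S,4R,5S,6S,8R,9Z)-3,5-(isopropylidenedioxy)-2,4,6,8-tetramethyl-9-[(triethylsilyl)oxy]undec-9-enoate | CC[Si](CC)(CC)OC[C@@H](C)[C@@H](C)OC(=O)[C@H](C)[C@H]1OC(C)(C)O[C@H]([C@H]1C)[C@@H](C)C[C@@H](C)/C(O[Si](CC)(CC)CC)=C/C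
F3 | step 21 | (2R,3R)-3-methyl-4-[(triethylsilyl)oxy]butan-2-yl (2R,3S,4R,5S,6S,8R,10RS)-10-bromo-3,5-(isopropylidenedioxy)-2,4,6,8-tetramethyl-9-oxoundecanoate | CC[Si](CC)(CC)OC[C@@H](C)[C@@H](C)OC(=O)[C@H](C)[C@H]1OC(C)(C)O[C@H]([C@H]1C)[C@@H](C)C[C@@H](C)C(=O)C(Br)C
F4 | step 21 | (2R,3R)-4-hydroxy-3-methylbutan-2-yl (2R,3S,4R,5S,6S,8R,10RS)-10-bromo-3,5-(isopropylidenedioxy)-2,4,6,8-tetramethyl-9-oxoundecanoate | OC[C@@H](C)[C@@H](C)OC(=O)[C@H](C)[C@H]1OC(C)(C)O[C@H]([C@H]1C)[C@@H](C)C[C@@H](C)C(=O)C(Br)C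
F5 | step 21 | (2R,3S)-3-methyl-4-oxobutan-2-yl (2R,3S,4R,5S,6S,8R,10RS)-10-bromo-3,5-(isopropylidenedioxy)-2,4,6,8-tetramethyl-9-oxoundecanoate | O=C[C@@H](C)[C@@H](C)OC(=O)[C@H](C)[C@H]1OC(C)(C)O[C@H]([C@H]1C)[C@@H](C)C[C@@H](C)C(=O)C(Br)C
F6 | step 20 | (2R,3S)-3-methyl-4-oxobutan-2-yl (2R,3S,4R,5S,6S,8R,9RS)-9-hydroxy-3,5-(isopropylidenedioxy)-2,4,6,8-tetramethylundec-10-enoate | O=C[C@@H](C)[C@@H](C)OC(=O)[C@H](C)[C@H]1OC(C)(C)O[C@H]([C@H]1C)[C@@H](C)C[C@@H](C)C(O)C=C
F7 | step 18 | S-ethyl (2R,3S,4R,5S,6S,8R,9RS)-9-[(tert-butyldimethylsilyl)oxy]-3,5-(isopropylidenedioxy)-2,4,6,8-tetramethylundec-10-enethioate | CCSC(=O)[C@H](C)[C@H]1OC(C)(C)O[C@H]([C@H]1C)[C@@H](C)C[C@@H](C)C(O[Si](C)(C)C(C)(C)C)C=C
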